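**Assumption:** kazinol C has no stereocentre and no stereogenic double bond, so "single enantiomer" is read as the one achiral compound drawn; no stereocontrol is needed.

## Retrosynthetic overview

1. Kazinol C ⇒ a 1,3-diarylpropan-1-one with the carbonyl on ring A, by reductive removal of C=O and loss of the MOM groups. The 1,1-dimethylallyl group of ring A ⇒ aromatic Claisen shift of a 4-O-prenyl ether.
2. The C2 prenyl group of ring B ⇒ Suzuki–Miyaura prenylation of a remaining, hindered C–Br.
3. Key disconnection: the CH2(β)–aryl(ring B) bond ⇒ a ketone homoenolate (a 1-arylcyclopropanol opened by Pd) plus the less hindered C–Br of an ortho-dibromide.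
4. Cyclopropanol ⇒ Kulinkovich reaction on a methyl 2,4-dihydroxybenzoate derivative. Dibromide ⇒ 4,5-dibromocatechol by MOM protection and ortho-lithiation/prenylation.
5. Ring order: no ring of the target is built (both arenes are bought). The only ring made is the sacrificial cyclopropane (step 5), opened again in step 6.

## Route

**Step 1**
Reactants: 1 4,5-dibromobenzene-1,2-diol
Product: 2 1,2-dibromo-4,5-bis(methoxymethoxy)benzene
Conditions: MOMCl (2.5 equiv), i-Pr2NEt (3 equiv), CH2Cl2, 0 °C to rt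
Reagents that add atoms: chloromethyl methyl ether (MOMCl), COCCl
Why: MOM ether formation on both acidic catechol hydroxyls is routine, and the MOM groups later acidify the ortho C–H and survive LiN(i-Pr)2, Grignard and Pd chemistry; no stereocentre is formed.

**Step 2**
Reactants: 2 1,2-dibromo-4,5-bis(methoxymethoxy)benzene
Product: 4 1,2-dibromo-4,5-bis(methoxymethoxy)-3-(3-methylbut-2-en-1-yl)benzene, via aryllithium 3 (not isolated)
Conditions: LiN(i-Pr)2 (1.1 equiv), THF, −78 °C, 1 h; CuBr·SMe2 (10 mol %), prenyl bromide (1.3 equiv), −78 to −30 °C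
Reagents that add atoms: prenyl bromide (1-bromo-3-methylbut-2-ene), CC(C)=CCBr
Why: Directed ortho-metalation: the C3–H flanked by OMOM and Br is the most acidic site, LiN(i-Pr)2 deprotonates without Br/Li exchange, aryllithium 3 is stable at −78 °C, and Cu-catalysed SN2 allylation with prenyl bromide gives the linear prenyl arene.

**Step 3**
Reactants: 5 methyl 2,4-dihydroxybenzoate
Product: 6 methyl 2-hydroxy-4-[(3-methylbut-2-en-1-yl)oxy]benzoate
Conditions: prenyl bromide (1.1 equiv), K2CO3 (1.5 equiv), acetone, reflux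
Reagents that add atoms: prenyl bromide (1-bromo-3-methylbut-2-ene), CC(C)=CCBr
Why: Williamson etherification; the 2-OH is locked in a hydrogen bond to the ester carbonyl, so only the 4-OH is alkylated.

**Step 4**
Reactants: 6 methyl 2-hydroxy-4-[(3-methylbut-2-en-1-yl)oxy]benzoate
Product: 7 methyl 2-(methoxymethoxy)-4-[(3-methylbut-2-en-1-yl)oxy]benzoate
Conditions: NaH (1.3 equiv), MOMCl (1.3 equiv), DMF, 0 °C to rt
Reagents that add atoms: chloromethyl methyl ether (MOMCl), COCCl
Why: MOM ether formation after NaH breaks the chelate of the 2-OH; this removes the acidic proton before the Grignard step and removes the chelation that would steer the later Claisen shift toward C3.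

**Step 5**
Reactants: 7 methyl 2-(methoxymethoxy)-4-[(3-methylbut-2-en-1-yl)oxy]benzoate
Product: 8 1-{2-(methoxymethoxy)-4-[(3-methylbut-2-en-1-yl)oxy]phenyl}cyclopropan-1-ol
Conditions: EtMgBr (3.2 equiv), Ti(OiPr)4 (20 mol %), THF/Et2O, 0 °C to rt; aq. NH4Cl
Reagents that add atoms: ethylmagnesium bromide, CC[Mg]Br
Why: Kulinkovich cyclopropanation: the titanacyclopropane made from EtMgBr and Ti(OiPr)4 adds to the ester as a 1,2-dicarbanion to give the 1-arylcyclopropanol, while the trisubstituted prenyl alkene does not enter ligand exchange at titanium.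

**Step 6 (key step)**
Reactants: 8 1-{2-(methoxymethoxy)-4-[(3-methylbut-2-en-1-yl)oxy]phenyl}cyclopropan-1-ol; 4 1,2-dibromo-4,5-bis(methoxymethoxy)-3-(3-methylbut-2-en-1-yl)benzene
Product: 9 3-[2-bromo-4,5-bis(methoxymethoxy)-3-(3-methylbut-2-en-1-yl)phenyl]-1-{2-(methoxymethoxy)-4-[(3-methylbut-2-en-1-yl)oxy]phenyl}propan-1-one
Conditions: Pd(OAc)2 (5 mol %), XPhos (10 mol %), Cs2CO3 (2 equiv), toluene, 80 °C; 8 (1.0 equiv), 4 (1.1 equiv)
Reagents that add atoms: none
Why: Pd-catalysed ring-opening cross-coupling of a cyclopropanol (ketone homoenolate arylation): oxidative addition goes to the C1–Br that has only one ortho substituent, the Pd cyclopropanolate undergoes β-carbon elimination to a β-palladio ketone (a homoenolate whose nucleophilic β-carbon is the position that is electrophilic in the parent enone), and XPhos-promoted reductive elimination forms the CH2–aryl bond faster than β-hydride elimination, leaving the doubly flanked C2–Br untouched; no stereocentre is formed.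

**Step 7**
Reactants: 9 3-[2-bromo-4,5-bis(methoxymethoxy)-3-(3-methylbut-2-en-1-yl)phenyl]-1-{2-(methoxymethoxy)-4-[(3-methylbut-2-en-1-yl)oxy]phenyl}propan-1-one
Product: 10 3-[4,5-bis(methoxymethoxy)-2,3-bis(3-methylbut-2-en-1-yl)phenyl]-1-{2-(methoxymethoxy)-4-[(3-methylbut-2-en-1-yl)oxy]phenyl}propan-1-one
Conditions: prenylB(pin) (2 equiv), PdCl2(IPent)(3-chloropyridine) (4 mol %; IPent = 1,3-bis(2,6-di(pentan-3-yl)phenyl)imidazol-2-ylidene), 5 M KOH (aq), THF, 70 °C
Reagents that add atoms: 3-methylbut-2-enylboronic acid pinacol ester (prenylB(pin)), CC(C)=CCB1OC(C)(C)C(C)(C)O1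
Why: α-Selective Suzuki–Miyaura allylation: the bulky NHC–Pd catalyst accepts the doubly ortho-substituted bromide and reductive elimination takes place at the unsubstituted terminus of the prenyl–Pd unit, giving the linear prenyl group; the aryl prenyl ether, ketone and MOM ethers tolerate aqueous KOH.

**Step 8**
Reactants: 10 3-[4,5-bis(methoxymethoxy)-2,3-bis(3-methylbut-2-en-1-yl)phenyl]-1-{2-(methoxymethoxy)-4-[(3-methylbut-2-en-1-yl)oxy]phenyl}propan-1-one
Product: 12 3-[4,5-bis(methoxymethoxy)-2,3-bis(3-methylbut-2-en-1-yl)phenyl]-1-[4-hydroxy-2-(methoxymethoxy)-5-(2-methylbut-3-en-2-yl)phenyl]propan-1-one, via cyclohexadienone 11 (not isolated)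
Conditions: EtOH/H2O (4:1), 130 °C, sealed tube, Ar
Reagents that add atoms: none
Why: Aromatic Claisen rearrangement ([3,3]-sigmatropic shift): the O-prenyl group migrates with allyl inversion to C5 rather than to C3, which is squeezed between two oxygen substituents, the para position is blocked by the acyl group, and tautomerisation of dienone 11 restores the phenol, as known for closely related 2-alkoxy-4-prenyloxy aryl carbonyl compounds under water-accelerated conditions; the transient stereocentre of 11 is lost on tautomerisation.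

**Step 9**
Reactants: 12 3-[4,5-bis(methoxymethoxy)-2,3-bis(3-methylbut-2-en-1-yl)phenyl]-1-[4-hydroxy-2-(methoxymethoxy)-5-(2-methylbut-3-en-2-yl)phenyl]propan-1-one
Product: 13 1-[2,4-dihydroxy-5-(2-methylbut-3-en-2-yl)phenyl]-3-[4,5-dihydroxy-2,3-bis(3-methylbut-2-en-1-yl)phenyl]propan-1-one
Conditions: 3 M HCl (aq)/MeOH (1:6), 40 °C
Reagents that add atoms: none
Why: Acid-catalysed transacetalisation transfers the three MOM groups to methanol; dilute HCl at 40 °C is mild enough that the prenyl and 1,1-dimethylallyl groups are not cyclised onto the neighbouring phenols.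

**Step 10**
Reactants: 13 1-[2,4-dihydroxy-5-(2-methylbut-3-en-2-yl)phenyl]-3-[4,5-dihydroxy-2,3-bis(3-methylbut-2-en-1-yl)phenyl]propan-1-one
Product: 16 kazinol C [4-{3-[4,5-dihydroxy-2,3-bis(3-methylbut-2-en-1-yl)phenyl]propyl}-6-(2-methylbut-3-en-2-yl)benzene-1,3-diol], via tetrakis(ethyl carbonate) 14 (not isolated), via ortho-quinone methide 15 (not isolated)
Conditions: ClCO2Et (6 equiv), Et3N (7 equiv), THF, 0 °C; filter; NaBH4 (10 equiv), THF/H2O, 0 °C to rt; then 2 M NaOH, rt; Ar throughout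
Reagents that add atoms: none
Why: Reductive deoxygenation of an ortho-hydroxyaryl ketone through an ortho-quinone methide: hydride reduces the ketone of 14, the ortho ethoxycarbonyl group shifts to the new alkoxide and is expelled to give 15, a second hydride adds to its exocyclic carbon, and NaOH then hydrolyses the remaining carbonates, all under conditions that leave the three alkenes untouched.

## Compound list

1 | 4,5-dibromobenzene-1,2-diol (4,5-dibromocatechol) | Oc1cc(Br)c(Br)cc1O | starting material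
2 | 1,2-dibromo-4,5-bis(methoxymethoxy)benzene | COCOc1cc(Br)c(Br)cc1OCOC | intermediate
3 | [2,3-dibromo-5,6-bis(methoxymethoxy)phenyl]lithium | [Li]c1c(Br)c(Br)cc(OCOC)c1OCOC | intermediate
4 | 1,2-dibromo-4,5-bis(methoxymethoxy)-3-(3-methylbut-2-en-1-yl)benzene | COCOc1cc(Br)c(Br)c(CC=C(C)C)c1OCOC | intermediate
5 | methyl 2,4-dihydroxybenzoate | COC(=O)c1ccc(O)cc1O | starting material
6 | methyl 2-hydroxy-4-[(3-methylbut-2-en-1-yl)oxy]benzoate | COC(=O)c1ccc(OCC=C(C)C)cc1O | intermediate
7 | methyl 2-(methoxymethoxy)-4-[(3-methylbut-2-en-1-yl)oxy]benzoate | COCOc1cc(OCC=C(C)C)ccc1C(=O)OC | intermediate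
8 | 1-{2-(methoxymethoxy)-4-[(3-methylbut-2-en-1-yl)oxy]phenyl}cyclopropan-1-ol | COCOc1cc(OCC=C(C)C)ccc1C1(O)CC1 | intermediate
9 | 3-[2-bromo-4,5-bis(methoxymethoxy)-3-(3-methylbut-2-en-1-yl)phenyl]-1-{2-(methoxymethoxy)-4-[(3-methylbut-2-en-1-yl)oxy]phenyl}propan-1-one | COCOc1cc(OCC=C(C)C)ccc1C(=O)CCc1cc(OCOC)c(OCOC)c(CC=C(C)C)c1Br | intermediate
10 | 3-[4,5-bis(methoxymethoxy)-2,3-bis(3-methylbut-2-en-1-yl)phenyl]-1-{2-(methoxymethoxy)-4-[(3-methylbut-2-en-1-yl)oxy]phenyl}propan-1-one | COCOc1cc(OCC=C(C)C)ccc1C(=O)CCc1cc(OCOC)c(OCOC)c(CC=C(C)C)c1CC=C(C)C | intermediate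
11 | 3-[4,5-bis(methoxymethoxy)-2,3-bis(3-methylbut-2-en-1-yl)phenyl]-1-[6-(methoxymethoxy)-3-(2-methylbut-3-en-2-yl)-4-oxocyclohexa-1,5-dien-1-yl]propan-1-one (racemic at the ring sp3 carbon) | COCOC1=CC(=O)C(C(C)(C)C=C)C=C1C(=O)CCc1cc(OCOC)c(OCOC)c(CC=C(C)C)c1CC=C(C)C | intermediate
12 | 3-[4,5-bis(methoxymethoxy)-2,3-bis(3-methylbut-2-en-1-yl)phenyl]-1-[4-hydroxy-2-(methoxymethoxy)-5-(2-methylbut-3-en-2-yl)phenyl]propan-1-one | COCOc1cc(O)c(C(C)(C)C=C)cc1C(=O)CCc1cc(OCOC)c(OCOC)c(CC=C(C)C)c1CC=C(C)C | intermediate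
13 | 1-[2,4-dihydroxy-5-(2-methylbut-3-en-2-yl)phenyl]-3-[4,5-dihydroxy-2,3-bis(3-methylbut-2-en-1-yl)phenyl]propan-1-one | C=CC(C)(C)c1cc(C(=O)CCc2cc(O)c(O)c(CC=C(C)C)c2CC=C(C)C)c(O)cc1O | intermediate
14 | tetrakis(ethyl carbonate) of 13 (all four phenols as OCO2Et) | C=CC(C)(C)c1cc(C(=O)CCc2cc(OC(=O)OCC)c(OC(=O)OCC)c(CC=C(C)C)c2CC=C(C)C)c(OC(=O)OCC)cc1OC(=O)OCC | intermediate
15 | ortho-quinone methide of ring A carrying three ethyl carbonates (exocyclic C=C geometry not defined) | C=CC(C)(C)C1=CC(=CCCc2cc(OC(=O)OCC)c(OC(=O)OCC)c(CC=C(C)C)c2CC=C(C)C)C(=O)C=C1OC(=O)OCC | intermediate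
16 | kazinol C, 4-{3-[4,5-dihydroxy-2,3-bis(3-methylbut-2-en-1-yl)phenyl]propyl}-6-(2-methylbut-3-en-2-yl)benzene-1,3-diol | C=CC(C)(C)c1cc(CCCc2cc(O)c(O)c(CC=C(C)C)c2CC=C(C)C)c(O)cc1O | target

## Step count and risks

Total steps: 10. Longest linear sequence: 8 (steps 3 to 10, from 5); the ring B branch (steps 1 and 2) joins at step 6.

**Step 6.** The risks are site selection between the two C–Br bonds of 4, β-hydride elimination of the homoenolate, and Pd ionisation of the aryl prenyl ether at 80 °C. The fallback sets out from 4 and comes back at 9; it tells the two halogens apart before the coupling instead of during it. Copper-catalysed aromatic halogen exchange (CuI, trans-N,N′-dimethylcyclohexane-1,2-diamine, NaI, dioxane, 110 °C) should be strongly slowed by a second ortho substituent. It should therefore convert only the C1–Br into the iodide, giving 2-bromo-1-iodo-4,5-bis(methoxymethoxy)-3-(3-methylbut-2-en-1-yl)benzene F1. Cyclopropanol 8 is then coupled with F1 under the same Pd(OAc)2/XPhos/Cs2CO3 system at 50 °C. There the identity of the halogen, and not only sterics, decides the site of oxidative addition, and the lower temperature spares the prenyl ether; the product is 9.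

**Step 7.** The risks at a bromide flanked by two alkyl groups are low conversion, protodebromination or some branched isomer. The fallback sets out from 9 and comes back at 10. Stille coupling with the small, regiochemically unambiguous allyl group (allyltributylstannane, Pd(P(t-Bu)3)2, dioxane, 100 °C) gives 3-[4,5-bis(methoxymethoxy)-3-(3-methylbut-2-en-1-yl)-2-(prop-2-en-1-yl)phenyl]-1-{2-(methoxymethoxy)-4-[(3-methylbut-2-en-1-yl)oxy]phenyl}propan-1-one F2. Olefin cross-metathesis of F2 in 2-methylbut-2-ene with the second-generation Grubbs catalyst (H2IMes)(PCy3)Cl2Ru=CHPh then turns the allyl into the prenyl group and gives 10; the prenyl units already present only exchange degenerately.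

**Step 8.** The risks of a Claisen shift on the fully assembled ketone are the C3 isomer, loss of the prenyl group and thermal side reactions. The fallback sets out from 7 and comes back at 13; it moves the rearrangement to the simple ester, where it can be forced and isomers separated. Heating 7 (EtOH/H2O at 130 °C, or N,N-diethylaniline at 190 °C) gives methyl 4-hydroxy-2-(methoxymethoxy)-5-(2-methylbut-3-en-2-yl)benzoate F3. NaH/MOMCl gives methyl 2,4-bis(methoxymethoxy)-5-(2-methylbut-3-en-2-yl)benzoate F4. EtMgBr/Ti(OiPr)4 gives 1-[2,4-bis(methoxymethoxy)-5-(2-methylbut-3-en-2-yl)phenyl]cyclopropan-1-ol F5. Coupling with 4 as in step 6 gives 1-[2,4-bis(methoxymethoxy)-5-(2-methylbut-3-en-2-yl)phenyl]-3-[2-bromo-4,5-bis(methoxymethoxy)-3-(3-methylbut-2-en-1-yl)phenyl]propan-1-one F6. Prenylation as in step 7 gives 1-[2,4-bis(methoxymethoxy)-5-(2-methylbut-3-en-2-yl)phenyl]-3-[4,5-bis(methoxymethoxy)-2,3-bis(3-methylbut-2-en-1-yl)phenyl]propan-1-one F7. HCl/MeOH as in step 9 then removes all four MOM groups and gives 13.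

## Further compounds

F1 | step 6 | 2-bromo-1-iodo-4,5-bis(methoxymethoxy)-3-(3-methylbut-2-en-1-yl)benzene | COCOc1cc(I)c(Br)c(CC=C(C)C)c1OCOC
F2 | step 7 | 3-[4,5-bis(methoxymethoxy)-3-(3-methylbut-2-en-1-yl)-2-(prop-2-en-1-yl)phenyl]-1-{2-(methoxymethoxy)-4-[(3-methylbut-2-en-1-yl)oxy]phenyl}propan-1-one | COCOc1cc(OCC=C(C)C)ccc1C(=O)CCc1cc(OCOC)c(OCOC)c(CC=C(C)C)c1CC=C
F3 | step 8 | methyl 4-hydroxy-2-(methoxymethoxy)-5-(2-methylbut-3-en-2-yl)benzoate | COCOc1cc(O)c(C(C)(C)C=C)cc1C(=O)OC
F4 | step 8 | methyl 2,4-bis(methoxymethoxy)-5-(2-methylbut-3-en-2-yl)benzoate | COCOc1cc(OCOC)c(C(C)(C)C=C)cc1C(=O)OC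
F5 | step 8 | 1-[2,4-bis(methoxymethoxy)-5-(2-methylbut-3-en-2-yl)phenyl]cyclopropan-1-ol | COCOc1cc(OCOC)c(C(C)(C)C=C)cc1C1(O)CC1
F6 | step 8 | 1-[2,4-bis(methoxymethoxy)-5-(2-methylbut-3-en-2-yl)phenyl]-3-[2-bromo-4,5-bis(methoxymethoxy)-3-(3-methylbut-2-en-1-yl)phenyl]propan-1-one | COCOc1cc(OCOC)c(C(C)(C)C=C)cc1C(=O)CCc1cc(OCOC)c(OCOC)c(CC=C(C)C)c1Br
F7 | step 8 | 1-[2,4-bis(methoxymethoxy)-5-(2-methylbut-3-en-2-yl)phenyl]-3-[4,5-bis(methoxymethoxy)-2,3-bis(3-methylbut-2-en-1-yl)phenyl]propan-1-one | COCOc1cc(OCOC)c(C(C)(C)C=C)cc1C(=O)CCc1cc(OCOC)c(OCOC)c(CC=C(C)C)c1CC=C(C)C
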